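**Retrosynthetic overview**
1. Target ⇐ C8 acetate and C11 angelate put on last; C11–OH from convex-face hydroxylation of the cis-fused 12,6-lactone enolate; lactone from the C7 isopropenyl group and the C6 hydroxyl.
2. (1(10)Z,4E)-Cyclodeca-1,5-diene ⇐ anionic oxy-Cope [3,3] rearrangement of a cis-1-isopropenyl-2-methyl-2-vinylcyclohexanol (forms C2–C3, cleaves C5–C10); the enolate is trapped as its triflate and reduced to C4=C5–H.
3. That cyclohexanol ⇐ (R)-(−)-carvone, which supplies C7; O8 by γ-hydroxylation, O6 by α'-hydroxylation then Mitsunobu inversion, the C10 quaternary centre by reductive vinylation anti to the axial C6 aryloxy group, then isopropenyl addition at C5.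
4. Ring order: six-membered ring (bought in carvone) → ten-membered carbocycle (sigmatropic ring expansion) → γ-lactone.

Assumption: the SMILES is taken as drawn, i.e. C1=C10 Z, C4=C5 E and (6S,7R,8S,11S). Six-membered intermediates use carvone numbering (C1 carbonyl, C2 methyl-bearing, C5 isopropenyl-bearing); ten-membered ones use germacrane numbering; "cis/trans" is relative to the isopropenyl group (later C11) unless stated.

**Step 1**
Reactants: 1 (R)-(−)-carvone
Product: 3 trans-4-hydroxycarvone, via trans-4-hydroperoxycarvone 2 (not isolated)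
Conditions: Cu(OSO2CF3)2 (10 mol%), 1,1,3,3-tetramethylguanidine (20 mol%), O2 (1 atm), THF, 0 °C; then PPh3
Reagents that add atoms: dioxygen (O=O)
Why: Copper-catalysed vinylogous aerobic oxidation of the extended dienolate (γ-hydroxylation), with O2 attacking C4 anti to the adjacent C5 isopropenyl so the new C4–O centre is trans to it, and PPh3 reducing the hydroperoxide.

**Step 2**
Reactants: 3 trans-4-hydroxycarvone
Product: 4 (4S,5R)-4-(tert-butyldimethylsilyloxy)-2-methyl-5-(prop-1-en-2-yl)cyclohex-2-en-1-one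
Conditions: t-BuMe2SiCl, imidazole, DMF, 0 °C → rt
Reagents that add atoms: tert-butyldimethylsilyl chloride (CC(C)(C)[Si](C)(C)Cl)
Why: Silyl ether protection of the allylic alcohol, with no stereocentre touched.

**Step 3**
Reactants: 4 the silyl ether
Product: 6 6-hydroxy enone (6-OH trans to the 5-isopropenyl), via lithium dienolate 5 (not isolated)
Conditions: LiN(i-Pr)2, THF, −78 °C; then (±)-2-(phenylsulfonyl)-3-phenyloxaziridine, −78 °C
Reagents that add atoms: 2-(phenylsulfonyl)-3-phenyloxaziridine (O=S(=O)(c1ccccc1)N1OC1c1ccccc1)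
Why: Kinetic α'-deprotonation and Davis enolate hydroxylation, the oxidant approaching C6 anti to the neighbouring isopropenyl group to give the trans alcohol.

**Step 4**
Reactants: 6 the trans α'-hydroxy enone
Product: 7 6-(4-methoxyphenoxy) enone (aryloxy cis to the 5-isopropenyl)
Conditions: PPh3, diisopropyl azodicarboxylate, 4-methoxyphenol, toluene, 0 °C → rt
Reagents that add atoms: 4-methoxyphenol (COc1ccc(O)cc1)
Why: Mitsunobu etherification with SN2 inversion at the carbonyl-activated C6, which sets the final C6–O configuration (cis to the future C11) and protects it.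

**Step 5**
Reactants: 7 the cis aryloxy enone
Product: 9 2-methyl-2-[2-(phenylsulfinyl)ethyl]cyclohexanone (chain trans, methyl cis to the isopropenyl), via lithium enolate 8 (not isolated)
Conditions: LiBH(s-Bu)3, THF, −78 °C; then phenyl vinyl sulfoxide, −78 → −30 °C; AcOH
Reagents that add atoms: phenyl vinyl sulfoxide (C=CS(=O)c1ccccc1)
Why: Conjugate hydride reduction gives the regiodefined enolate, whose C6 aryloxy group is held axial by allylic strain on the isopropenyl face, so Michael addition to the vinyl cation equivalent builds the quaternary carbon from the opposite face.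

**Step 6**
Reactants: 9 the keto sulfoxide
Product: 10 2-methyl-2-vinylcyclohexanone (vinyl trans to the isopropenyl)
Conditions: toluene, CaCO3, 110 °C
Reagents that add atoms: none
Why: Thermal sulfoxide syn-elimination can only use the CH2 next to the quaternary carbon, so it unveils the vinyl group without touching a stereocentre.

**Step 7**
Reactants: 10 the vinyl ketone
Product: 11 1,5-di(prop-1-en-2-yl)-2-vinylcyclohexan-1-ol (1-isopropenyl cis to the 2-vinyl; 1-OH cis to the 6-aryloxy)
Conditions: CH2=C(CH3)MgBr, LaCl3·2LiCl (30 mol%), THF, −20 → 0 °C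
Reagents that add atoms: isopropenylmagnesium bromide (CC(=C)[Mg]Br)
Why: Lanthanide-assisted Grignard 1,2-addition to the hindered ketone occurs anti to the α-aryloxy group and the axial α-methyl (Felkin–Anh control), placing the new isopropenyl cis to the vinyl group.

**Step 8**
Reactants: 11 the cis-dialkenyl cyclohexanol
Product: 14 ten-membered enol triflate, via potassium alkoxide 12 (not isolated), via potassium enolate 13 (not isolated)
Conditions: KH, 18-crown-6, THF, 0 → 40 °C; then PhN(SO2CF3)2, −78 → 0 °C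
Reagents that add atoms: N-phenylbis(trifluoromethanesulfonimide) (O=S(=O)(N(c1ccccc1)S(=O)(=O)C(F)(F)F)C(F)(F)F)
Why: Anionic oxy-Cope [3,3]-sigmatropic rearrangement through a chair transition state (axial isopropenyl, equatorial vinyl) forms C2–C3 and the ten-membered ring with the 1(10)Z alkene and an enolate of defined geometry (O cis to C3) that is trapped as the triflate; C5 and C10 are consumed while C6, C7 and C8 are untouched.

**Step 9**
Reactants: 14 the enol triflate
Product: 15 (1(10)Z,4E)-6-(4-methoxyphenoxy)-8-(tert-butyldimethylsilyloxy)germacra-1(10),4,11(12)-triene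
Conditions: Pd(OAc)2 (5 mol%), PPh3, HCO2H, n-Bu3N, DMF, 50 °C
Reagents that add atoms: none
Why: Palladium-catalysed formate reduction of the enol triflate (oxidative addition to zerovalent palladium, hydride transfer, reductive elimination) replaces OTf by H with retention, fixing the 4E alkene.

**Step 10**
Reactants: 15 the triene
Product: 17 C12 primary alcohol (C11 epimers), via B-alkyl-9-BBN borane 16 (not isolated)
Conditions: 9-BBN-H, THF, 0 °C → rt; then NaOH, H2O2, 0 °C
Reagents that add atoms: hydrogen peroxide (OO)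
Why: Anti-Markovnikov hydroboration–oxidation in which 9-BBN selects the unhindered 1,1-disubstituted alkene over the two trisubstituted ring alkenes; the C11 epimer mixture is harmless because C11 is reset in step 13.

**Step 11**
Reactants: 17 the aryl ether alcohol
Product: 18 germacradiene-6,12-diol 8-silyl ether
Conditions: (NH4)2Ce(NO3)6, pyridine, MeCN/H2O (4:1), 0 °C
Reagents that add atoms: none
Why: Oxidative dearylation of the 4-methoxyphenyl ether (electron-transfer oxidation to the quinone) frees the C6 hydroxyl with its C–O bond, and hence its configuration, intact.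

**Step 12**
Reactants: 18 the 6,12-diol
Product: 21 8-(tert-butyldimethylsilyloxy)germacra-1(10)Z,4E-dien-12,6-olide (cis-fused; C11 epimers), via hydroxy aldehyde 19 (not isolated), via lactol 20 (not isolated)
Conditions: TEMPO (20 mol%), PhI(OAc)2, CH2Cl2, rt
Reagents that add atoms: none
Why: Oxoammonium (TEMPO) oxidation of the primary alcohol, lactol closure onto the cis C6 hydroxyl and a second oxidation give the cis-fused γ-lactone (oxidative lactonisation), the ring fusion being fixed by C6 and C7.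

**Step 13**
Reactants: 21 the lactone
Product: 23 11-hydroxy lactone (OH cis to H7), via lithium lactone enolate 22 (not isolated)
Conditions: LiN(i-Pr)2, THF, −78 °C; then (±)-2-(phenylsulfonyl)-3-phenyloxaziridine, −78 °C
Reagents that add atoms: 2-(phenylsulfonyl)-3-phenyloxaziridine (O=S(=O)(c1ccccc1)N1OC1c1ccccc1)
Why: Davis hydroxylation of the lactone enolate from the convex face of the cis-fused bicycle (the face of H6 and H7) sets C11 as 11S, with the methyl group towards the carbocycle.

**Step 14**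
Reactants: 23 the tertiary alcohol
Product: 25 11-angeloyloxy 8-silyl ether, via lithium alkoxide 24 (not isolated)
Conditions: LiN(SiMe3)2, THF, −78 °C; then angelic anhydride, −78 → 0 °C
Reagents that add atoms: angelic anhydride (C/C=C(/C)C(=O)OC(=O)/C(C)=C\C)
Why: O-acylation of the preformed tertiary lithium alkoxide with the anhydride, which avoids the amine-catalysed Z to E isomerisation of the angelate and touches no stereocentre.

**Step 15**
Reactants: 25 the silyl ether
Product: 27 target CNP0148966.1, via C8 alcohol 26 (not isolated)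
Conditions: HF·pyridine, pyridine, THF, 0 °C → rt; then Ac2O, DMAP, rt
Reagents that add atoms: acetic anhydride (CC(=O)OC(C)=O)
Why: Buffered fluoride desilylation followed by DMAP-catalysed acetylation of the only free hydroxyl, with retention at C8.

**Compound list**
1 | (R)-(−)-carvone, (5R)-2-methyl-5-(prop-1-en-2-yl)cyclohex-2-en-1-one | O=C1C[C@H](C(C)=C)CC=C1C | starting material
2 | (4S,5R)-4-hydroperoxy-2-methyl-5-(prop-1-en-2-yl)cyclohex-2-en-1-one (OOH trans to isopropenyl) | O=C1C[C@H](C(C)=C)[C@@H](OO)C=C1C | intermediate (not isolated)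
3 | (4S,5R)-4-hydroxy-2-methyl-5-(prop-1-en-2-yl)cyclohex-2-en-1-one (trans-4-hydroxycarvone) | O=C1C[C@H](C(C)=C)[C@@H](O)C=C1C | intermediate
4 | (4S,5R)-4-(tert-butyldimethylsilyloxy)-2-methyl-5-(prop-1-en-2-yl)cyclohex-2-en-1-one | O=C1C[C@H](C(C)=C)[C@@H](O[Si](C)(C)C(C)(C)C)C=C1C | intermediate
5 | lithium cross-conjugated dienolate of 4 (C1=C6 enolate) | [Li]OC1=C[C@H](C(C)=C)[C@@H](O[Si](C)(C)C(C)(C)C)C=C1C | intermediate (not isolated)
6 | 6-hydroxy derivative of 4; 6-OH and 4-OSi both trans to the 5-isopropenyl | O=C1[C@@H](O)[C@H](C(C)=C)[C@@H](O[Si](C)(C)C(C)(C)C)C=C1C | intermediate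
7 | 6-(4-methoxyphenoxy) derivative of 4; aryloxy cis, 4-OSi trans to the 5-isopropenyl | O=C1[C@H](Oc2ccc(OC)cc2)[C@H](C(C)=C)[C@@H](O[Si](C)(C)C(C)(C)C)C=C1C | intermediate
8 | lithium C1=C2 enolate from conjugate reduction of 7 | CC1=C(O[Li])[C@H](Oc2ccc(OC)cc2)[C@H](C(C)=C)[C@@H](O[Si](C)(C)C(C)(C)C)C1 | intermediate (not isolated)
9 | 4-(tert-butyldimethylsilyloxy)-6-(4-methoxyphenoxy)-2-methyl-2-[2-(phenylsulfinyl)ethyl]-5-(prop-1-en-2-yl)cyclohexan-1-one; 2-methyl and 6-aryloxy cis, sulfinylethyl and 4-OSi trans to the isopropenyl; sulfur epimers | O=C1[C@H](Oc2ccc(OC)cc2)[C@H](C(C)=C)[C@@H](O[Si](C)(C)C(C)(C)C)C[C@@]1(C)CCS(=O)c1ccccc1 | intermediate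
10 | 2-vinyl analogue of 9 (2-methyl cis, 2-vinyl trans to the isopropenyl) | O=C1[C@H](Oc2ccc(OC)cc2)[C@H](C(C)=C)[C@@H](O[Si](C)(C)C(C)(C)C)C[C@@]1(C)C=C | intermediate
11 | 4-(tert-butyldimethylsilyloxy)-6-(4-methoxyphenoxy)-2-methyl-1,5-di(prop-1-en-2-yl)-2-vinylcyclohexan-1-ol; 1-OH, 2-methyl and 6-aryloxy on the face of the 5-isopropenyl; 1-isopropenyl, 2-vinyl and 4-OSi on the other face | O[C@]1(C(C)=C)[C@H](Oc2ccc(OC)cc2)[C@H](C(C)=C)[C@@H](O[Si](C)(C)C(C)(C)C)C[C@@]1(C)C=C | intermediate
12 | potassium alkoxide of 11 | [K]O[C@]1(C(C)=C)[C@H](Oc2ccc(OC)cc2)[C@H](C(C)=C)[C@@H](O[Si](C)(C)C(C)(C)C)C[C@@]1(C)C=C | intermediate (not isolated)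
13 | potassium (1(10)Z)-6-(4-methoxyphenoxy)-8-(tert-butyldimethylsilyloxy)germacra-1(10),4,11(12)-trien-5-olate (enolate O cis to C3) | COc1ccc(O[C@H]2/C(O[K])=C(\C)CC/C=C(/C)C[C@H](O[Si](C)(C)C(C)(C)C)[C@H]2C(C)=C)cc1 | intermediate (not isolated)
14 | corresponding C5 enol triflate (OTf cis to C3) | COc1ccc(O[C@H]2/C(OS(=O)(=O)C(F)(F)F)=C(\C)CC/C=C(/C)C[C@H](O[Si](C)(C)C(C)(C)C)[C@H]2C(C)=C)cc1 | intermediate
15 | (1(10)Z,4E)-6-(4-methoxyphenoxy)-8-(tert-butyldimethylsilyloxy)germacra-1(10),4,11(12)-triene (6-O cis, 8-O trans to C11) | COc1ccc(O[C@H]2/C=C(\C)CC/C=C(/C)C[C@H](O[Si](C)(C)C(C)(C)C)[C@H]2C(C)=C)cc1 | intermediate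
16 | B-(germacradien-12-yl)-9-borabicyclo[3.3.1]nonane from 15 (C11 epimers) | COc1ccc(O[C@H]2/C=C(\C)CC/C=C(/C)C[C@H](O[Si](C)(C)C(C)(C)C)[C@H]2C(C)CB2C3CCCC2CCC3)cc1 | intermediate (not isolated)
17 | 6-(4-methoxyphenoxy)-8-(tert-butyldimethylsilyloxy)germacra-1(10)Z,4E-dien-12-ol (C11 epimers) | COc1ccc(O[C@H]2/C=C(\C)CC/C=C(/C)C[C@H](O[Si](C)(C)C(C)(C)C)[C@H]2C(C)CO)cc1 | intermediate
18 | 8-(tert-butyldimethylsilyloxy)germacra-1(10)Z,4E-diene-6,12-diol (C11 epimers) | O[C@H]1/C=C(\C)CC/C=C(/C)C[C@H](O[Si](C)(C)C(C)(C)C)[C@H]1C(C)CO | intermediate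
19 | 6-hydroxy-8-(tert-butyldimethylsilyloxy)germacra-1(10)Z,4E-dien-12-al (C11 epimers) | O[C@H]1/C=C(\C)CC/C=C(/C)C[C@H](O[Si](C)(C)C(C)(C)C)[C@H]1C(C)C=O | intermediate (not isolated)
20 | corresponding cis-fused 12,6-lactol | CC1C(O)O[C@H]2/C=C(\C)CC/C=C(/C)C[C@H](O[Si](C)(C)C(C)(C)C)[C@H]21 | intermediate (not isolated)
21 | 8-(tert-butyldimethylsilyloxy)germacra-1(10)Z,4E-dien-12,6-olide, cis-fused (C11 epimers) | CC1C(=O)O[C@H]2/C=C(\C)CC/C=C(/C)C[C@H](O[Si](C)(C)C(C)(C)C)[C@H]21 | intermediate
22 | lithium enolate of 21 | CC1=C(O[Li])O[C@H]2/C=C(\C)CC/C=C(/C)C[C@H](O[Si](C)(C)C(C)(C)C)[C@H]21 | intermediate (not isolated)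
23 | (11S)-11-hydroxy-8-(tert-butyldimethylsilyloxy)germacra-1(10)Z,4E-dien-12,6-olide (OH cis to H7) | O[C@]1(C)C(=O)O[C@H]2/C=C(\C)CC/C=C(/C)C[C@H](O[Si](C)(C)C(C)(C)C)[C@H]21 | intermediate
24 | lithium alkoxide of 23 | [Li]O[C@]1(C)C(=O)O[C@H]2/C=C(\C)CC/C=C(/C)C[C@H](O[Si](C)(C)C(C)(C)C)[C@H]21 | intermediate (not isolated)
25 | 11-angeloyloxy-8-(tert-butyldimethylsilyloxy)germacra-1(10)Z,4E-dien-12,6-olide | C/C=C(/C)C(=O)O[C@]1(C)C(=O)O[C@H]2/C=C(\C)CC/C=C(/C)C[C@H](O[Si](C)(C)C(C)(C)C)[C@H]21 | intermediate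
26 | 11-angeloyloxy-8-hydroxygermacra-1(10)Z,4E-dien-12,6-olide | C/C=C(/C)C(=O)O[C@]1(C)C(=O)O[C@H]2/C=C(\C)CC/C=C(/C)C[C@H](O)[C@H]21 | intermediate (not isolated)
27 | CNP0148966.1, (6S,7R,8S,11S)-8-acetoxy-11-angeloyloxygermacra-1(10)Z,4E-dien-12,6-olide | C/C=C(/C)C(=O)O[C@]1(C)C(=O)O[C@H]2/C=C(\C)CC/C=C(/C)C[C@H](OC(C)=O)[C@H]21 | target

**Totals:** 15 steps; longest linear sequence 15 steps from 1.

**Steps most likely to fail**

Step 1. A secondary γ-position can over-oxidise to the ene-dione, and the γ-hydroxy enone can aromatise under base. The fallback sets out from 1 and comes back at 3. KH in THF followed by t-BuMe2SiCl gives, through the thermodynamic extended dienolate, the linear tert-butyldimethylsilyl dienol ether F1. Dimethyldioxirane at −78 °C then oxidises the γ-carbon anti to the isopropenyl group (vinylogous Rubottom oxidation), and buffered fluoride work-up returns 3.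

Step 5. A quaternary carbon must form on a hindered enolate, and the facial sense rests on the axial C6 aryloxy group. The fallback sets out from 7 and comes back at 10. [(Ph3P)CuH]6 with Me3SiCl reduces the enone and traps the enolate as the trimethylsilyl enol ether F2. A BF3·OEt2-promoted Mukaiyama aldol addition to acetaldehyde, again anti to the axial aryloxy group, gives the 2-(1-hydroxyethyl) ketone F3. Syn-dehydration with methyl N-(triethylammoniosulfonyl)carbamate can only go towards the methyl group and returns 10.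

Step 8. The rearrangement must go through the chair with axial isopropenyl and equatorial vinyl; the other chair carries two 1,3-diaxial pairs and would give the 1(10)E,4Z isomer. The alkoxide, the aryl ether and triflation of a tetrasubstituted enolate add further risk. The fallback sets out from 11 and comes back at 14. Me3SiCl and imidazole give the trimethylsilyl ether F4. Heating in degassed 1,2-dichlorobenzene at 200 °C effects the neutral siloxy-Cope rearrangement through the same chair array to the trimethylsilyl enol ether F5. CsF with PhN(SO2CF3)2 in 1,2-dimethoxyethane then converts F5 into 14.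

**Further compounds**
F1 | step 1 | tert-butyldimethylsilyl (5S)-2-methyl-5-(prop-1-en-2-yl)cyclohexa-1,3-dien-1-yl ether | CC(C)(C)[Si](C)(C)OC1=C(C)C=C[C@@H](C(C)=C)C1
F2 | step 5 | trimethylsilyl C1=C2 enol ether of the 2,3-dihydro derivative of 7 | CC1=C(O[Si](C)(C)C)[C@H](Oc2ccc(OC)cc2)[C@H](C(C)=C)[C@@H](O[Si](C)(C)C(C)(C)C)C1
F3 | step 5 | 2-(1-hydroxyethyl) analogue of 10 (carbinol epimers; hydroxyethyl trans to the isopropenyl) | O=C1[C@H](Oc2ccc(OC)cc2)[C@H](C(C)=C)[C@@H](O[Si](C)(C)C(C)(C)C)C[C@@]1(C)C(C)O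
F4 | step 8 | trimethylsilyl ether of 11 | C[Si](C)(C)O[C@]1(C(C)=C)[C@H](Oc2ccc(OC)cc2)[C@H](C(C)=C)[C@@H](O[Si](C)(C)C(C)(C)C)C[C@@]1(C)C=C
F5 | step 8 | C5 trimethylsilyl enol ether corresponding to 13 | COc1ccc(O[C@H]2/C(O[Si](C)(C)C)=C(\C)CC/C=C(/C)C[C@H](O[Si](C)(C)C(C)(C)C)[C@H]2C(C)=C)cc1
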